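**Retrosynthetic overview**

1. Locants used below: C1 = quaternary carbon bearing C15H2OAc; C2 = CH2; C3 = CHOAc; C4 = CHOH; C5 = CMe2; C6 = quaternary apex carbon; C7 = CH2 bridge; cyclopropane C8 (on C7), C9 (on C1), C10 (methyl, on C11); C11 = CHOAc bridge; ring A = C1–C6.
2. Target ⇐ nortricyclanone 23 (C11 ketone, O3/O4 acetonide, C15–OTBS). The late steps only invert and acetylate C11 by cation capture, acetylate C15, and open a cyclic orthoacetate to put the acetyl group on the axial O3.
3. Key disconnection: 23 ⇐ tricyclic β,γ-unsaturated cyclobutanone 22 by a triplet 1,2-acyl shift. The four-membered ring C1–C6–C11–C9 expands to the five-membered ring C1–C6–C11–C10–C9 while C9–C8 closes the cyclopropane. The enabling feature is the strained cyclobutanone whose carbonyl C11 is held 1,3 to C10 of the C10=C8 double bond carried by its α-carbon C9 inside a bicyclo[3.1.1]heptene.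
4. 22 ⇐ monocyclic (Z)-dienoic acid 19 by intramolecular vinylketene–alkene [2+2] across the tetrasubstituted C1=C6 bond of ring A, anti to the acetonide (sets C1, C6, C9).
5. 19 ⇐ vinyl triflate 11 + (Z)-iodo ester 15 (Negishi); 11 ⇐ (S)-hydroxy ketone 1, whose carbinol (C4) relays to C3 by a hydroxyl-directed epoxidation. Ring order: ring A (bought) → cyclobutanone and cyclohexene (step 11) → three cyclopentanes and cyclopropane (step 12).

Key step: step 12

Remark: (S)-3-hydroxy-2,2-dimethylcyclohexan-1-one (1) and 4-methyl-5,6-dihydro-2H-pyran-2-one (12) are taken as purchasable; 1 is otherwise one step from 2,2-dimethylcyclohexane-1,3-dione by baker's-yeast reduction.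

**Route**

Step 1
Reactants: 1 (S)-3-hydroxy-2,2-dimethylcyclohexan-1-one
Product: 2 (S)-5-hydroxy-6,6-dimethylcyclohex-2-en-1-one
Conditions: Pd(O2CCF3)2 (5 mol %), DMSO (10 mol %), O2 (1 atm), AcOH, 80 °C
Reagents that add atoms: none
Why: Aerobic palladium-catalysed α,β-dehydrogenation of a cyclohexanone (enolate palladation, β-hydride elimination) should be regiospecific because only one α-carbon carries hydrogen and the gem-dimethyl carbon blocks aromatisation; the carbinol stereocentre is not touched.

Step 2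
Reactants: 2 (S)-5-hydroxy-6,6-dimethylcyclohex-2-en-1-one
Product: 4 (S)-3-hydroxy-2,2-dimethylcyclohex-4-en-1-one, via dilithium dienolate alkoxide 3 (not isolated)
Conditions: LiN(i-Pr)2 (2.3 equiv), THF/DMPU, −78 → −40 °C; then AcOH, −78 °C
Reagents that add atoms: none
Why: Enone deconjugation through the extended enolate: with the α′-carbon quaternary, the amide base can only remove a γ-hydrogen after the hydroxyl proton, and kinetic α-protonation of the dienolate should place the double bond β,γ, next to the carbinol, without touching the stereocentre.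

Step 3
Reactants: 4 (S)-3-hydroxy-2,2-dimethylcyclohex-4-en-1-one
Product: 6 (4S,5R)-4,5-dihydroxy-6,6-dimethylcyclohex-2-en-1-one, via cis-epoxy alcohol 5 (not isolated)
Conditions: VO(acac)2 (2 mol %), t-BuOOH, CH2Cl2, 0 °C; then Et3N (20 mol %), rt
Reagents that add atoms: tert-butyl hydroperoxide, CC(C)(C)OO
Why: Hydroxyl-directed vanadium-catalysed epoxidation should deliver oxygen syn to the allylic OH, and the β,γ-epoxy ketone then opens by E1cB with retention at the C–O carbon, so the new carbinol (C3) is cis to the old one (C4).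

Step 4
Reactants: 6 (4S,5R)-4,5-dihydroxy-6,6-dimethylcyclohex-2-en-1-one
Product: 7 (3aR,7aS)-2,2,4,4-tetramethyl-3a,7a-dihydro-1,3-benzodioxol-5(4H)-one
Conditions: 2,2-dimethoxypropane, PPTS (cat.), acetone, rt
Reagents that add atoms: 2,2-dimethoxypropane, COC(C)(C)OC
Why: Acid-catalysed transketalisation closes the dioxolane readily on a cis-1,2-diol and changes no stereocentre.

Step 5
Reactants: 7 (3aR,7aS)-2,2,4,4-tetramethyl-3a,7a-dihydro-1,3-benzodioxol-5(4H)-one
Product: 8 (3aR,7aS)-6-(hydroxymethyl)-2,2,4,4-tetramethyl-3a,7a-dihydro-1,3-benzodioxol-5(4H)-one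
Conditions: aq. CH2O (37 %), DMAP (20 mol %), THF/H2O, rt
Reagents that add atoms: formaldehyde, C=O
Why: The Morita–Baylis–Hillman reaction of a cyclic enone with formaldehyde under nucleophilic catalysis should install C15 on the α-carbon; no new stereocentre forms.

Step 6
Reactants: 8 (3aR,7aS)-6-(hydroxymethyl)-2,2,4,4-tetramethyl-3a,7a-dihydro-1,3-benzodioxol-5(4H)-one
Product: 9 (3aR,7aS)-6-{[tert-butyl(dimethyl)silyl]oxymethyl}-2,2,4,4-tetramethyl-3a,7a-dihydro-1,3-benzodioxol-5(4H)-one
Conditions: TBSCl, imidazole, DMF, rt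
Reagents that add atoms: tert-butyldimethylsilyl chloride, CC(C)(C)[Si](C)(C)Cl
Why: Standard silylation of a primary alcohol.

Step 7
Reactants: 9 (3aR,7aS)-6-{[tert-butyl(dimethyl)silyl]oxymethyl}-2,2,4,4-tetramethyl-3a,7a-dihydro-1,3-benzodioxol-5(4H)-one
Product: 11 (3aR,7aS)-6-{[tert-butyl(dimethyl)silyl]oxymethyl}-2,2,4,4-tetramethyl-3a,4,7,7a-tetrahydro-1,3-benzodioxol-5-yl trifluoromethanesulfonate, via lithium enolate 10 (not isolated)
Conditions: LiBH(s-Bu)3, THF, −78 °C; then PhNTf2, −78 → 0 °C
Reagents that add atoms: N-phenyl-bis(trifluoromethanesulfonimide), O=S(=O)(N(c1ccccc1)S(=O)(=O)C(F)(F)F)C(F)(F)F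
Why: Conjugate hydride reduction by the bulky borohydride (1,2-attack is disfavoured at a carbonyl flanked by a quaternary carbon) should give the tetrasubstituted enolate regiospecifically, and O-triflation traps it as the C6 vinyl triflate; no new stereocentre forms.

Step 8
Reactants: 12 4-methyl-5,6-dihydro-2H-pyran-2-one
Product: 15 methyl (Z)-5-iodo-3-methylpent-2-enoate, via trimethylsilyl ester 13 (not isolated), via iodo acid 14 (not isolated)
Conditions: Me3SiI (1.3 equiv), CHCl3, 50 °C; then MeOH (excess), 40 °C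
Reagents that add atoms: iodotrimethylsilane, C[Si](C)(C)I; methanol, CO
Why: Silyl iodide O-alkyl cleavage of a lactone (SN2 by iodide at the O–CH2 carbon) followed by acid-catalysed esterification in methanol should give the iodo ester, its (Z) geometry inherited from the ring.

Step 9
Reactants: 11 vinyl triflate; 15 methyl (Z)-5-iodo-3-methylpent-2-enoate
Product: 17 methyl (Z)-5-[(3aR,7aS)-6-{[tert-butyl(dimethyl)silyl]oxymethyl}-2,2,4,4-tetramethyl-3a,4,7,7a-tetrahydro-1,3-benzodioxol-5-yl]-3-methylpent-2-enoate, via alkylzinc iodide 16 (not isolated)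
Conditions: 15, Zn dust (I2-activated), DMA, 40 °C; then 11, Pd(dppf)Cl2 (5 mol %), THF, 60 °C
Reagents that add atoms: none
Why: Negishi sp2–sp3 cross-coupling: zinc insertion into the primary iodide tolerates the ester, and the primary alkylzinc should transmetalate to the hindered vinylpalladium and reductively eliminate faster than β-hydride elimination with the wide-bite-angle ligand; both alkene geometries are retained.

Step 10
Reactants: 17 coupled methyl ester
Product: 19 (Z)-5-[(3aR,7aS)-6-{[tert-butyl(dimethyl)silyl]oxymethyl}-2,2,4,4-tetramethyl-3a,4,7,7a-tetrahydro-1,3-benzodioxol-5-yl]-3-methylpent-2-enoic acid, via lithium carboxylate 18 (not isolated)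
Conditions: LiOH·H2O, THF/MeOH/H2O, 40 °C; then 1 M HCl to pH 3–4, 0 °C
Reagents that add atoms: lithium hydroxide, [Li+].[OH-]
Why: Saponification of the unhindered side-chain ester; silyl ether and acetonide are base-stable.

Step 11
Reactants: 19 (Z)-dienoic acid
Product: 22 tricyclic β,γ-unsaturated cyclobutanone (2-methylbicyclo[3.1.1]hept-2-en-6-one fused to ring A across C6–C1), via acyl chloride 20 (not isolated), via dienylketene 21 (not isolated)
Conditions: 1-chloro-N,N,2-trimethylprop-1-en-1-amine, CH2Cl2, 0 °C → rt; evaporate; then slow addition to Et3N (5 equiv), toluene, 110 °C (0.005 M)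
Reagents that add atoms: none
Why: Intramolecular vinylketene–alkene [2+2] cycloaddition: after neutral chlorination, Et3N removes a C8 hydrogen, which the (Z) geometry holds syn to the carbonyl, and the dienylketene should add across the electron-rich C1=C6 bond in the bridged mode (small sp carbon C11 onto the neopentyl C6, C9 onto C1), suprafacially on the alkene face anti to the acetonide, which sets C1 and C6, while the bridge fixes C9.

Step 12
Reactants: 22 tricyclic β,γ-unsaturated cyclobutanone
Product: 23 nortricyclanone (C11 ketone; cyclopropane C8–C9–C10; O3/O4 acetonide; C15–OTBS)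
Conditions: hν (300 nm), acetone (solvent and triplet sensitizer, degassed, 0.01 M), 20 °C
Reagents that add atoms: none
Why: Triplet energy transfer from acetone excites the β,γ-enone; bonding of the carbonyl carbon C11 to C10 gives a cyclopropyloxy diradical, cleavage of the C11–C9 bond (relief of cyclobutanone strain) completes the 1,2-acyl shift, and the C9/C8 1,3-diradical closes after intersystem crossing. The closest known reaction type is the oxa-di-π-methane rearrangement of bridged bicyclic β,γ-unsaturated ketones such as bicyclo[2.2.2]oct-5-en-2-ones. The five-membered ring C1–C6–C11–C10–C9 forms by ring expansion of the four-membered ring C1–C6–C11–C9 (C10 is inserted between C11 and C9); both six-membered rings of the bicycloheptene contract to the cyclopentanes C6–C7–C8–C10–C11 and C1–C6–C7–C8–C9; the cyclopropane C8–C9–C10 closes by 3-exo radical recombination C9–C8. C1 and C6 keep their configuration because none of their bonds breaks, and the new stereocentres C8, C9 and C10 can form only one way in the cage, since C11 stays tethered to C6 and C8 is held by C7. The step needs the 1,2-shift to win over α-cleavage and the 1,3-acyl shift: acetone absorbs the light and populates only the triplet, and the 1,3-shift isomer, should it form, is itself a β,γ-unsaturated cyclobutanone that the same 1,2-shift converts into 23.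

Step 13
Reactants: 23 nortricyclanone
Product: 24 C11 alcohol (hydroxyl on the ring A side of C11)
Conditions: LiAlH4, THF, 0 °C
Reagents that add atoms: none
Why: Hydride reduction of a cyclopropyl ketone; hydride should enter from the less crowded C7 side (the other side is screened by C2–C4 of ring A), leaving the hydroxyl over ring A, the epimer opposite to the target, which step 14 corrects.

Step 14
Reactants: 24 C11 alcohol
Product: 26 C11 acetate (acetoxy on the C7 side; target configuration), via mesylate 25 (not isolated)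
Conditions: Ms2O, Et3N, CH2Cl2, −20 °C; then Bu4NOAc (3 equiv), rt
Reagents that add atoms: tetrabutylammonium acetate, CCCC[N+](CCCC)(CCCC)CCCC.CC([O-])=O
Why: Solvolysis of a cyclopropylcarbinyl sulfonate: the mesylate should ionise to the delocalised nortricyclyl cation, which acetate captures at C11 from the open C7 side, so either C11 epimer of 24 converges on the target configuration.

Step 15
Reactants: 26 C11 acetate
Product: 27 C15 primary alcohol
Conditions: HF·pyridine, pyridine, THF, 0 °C → rt
Reagents that add atoms: none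
Why: Buffered fluoride cleavage of the primary silyl ether should spare the acetonide and the acetate.

Step 16
Reactants: 27 C15 primary alcohol
Product: 28 C11/C15 diacetate acetonide
Conditions: Ac2O, pyridine, DMAP (cat.), CH2Cl2, rt
Reagents that add atoms: acetic anhydride, CC(=O)OC(C)=O
Why: Acetylation of the only free hydroxyl group.

Step 17
Reactants: 28 C11/C15 diacetate acetonide
Product: 29 C3/C4 cis-diol diacetate
Conditions: AcOH/H2O (4:1), 50 °C
Reagents that add atoms: none
Why: Mild aqueous acid hydrolysis of the acetonide; the acetates should survive.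

Step 18
Reactants: 29 C3/C4 cis-diol diacetate
Product: 31 target CNP0197219.1, via cyclic orthoacetate 30 (not isolated)
Conditions: MeC(OMe)3, PPTS (cat.), CH2Cl2, rt; then AcOH/H2O (4:1), rt
Reagents that add atoms: trimethyl orthoacetate, CC(OC)(OC)OC; water, O
Why: Orthoester exchange on the cis-diol and kinetic hydrolysis of the 2-methoxy-1,3-dioxolane: the hemiorthoester should collapse with the acyl group on the axial oxygen, here O3 on the cage-locked chair of ring A, leaving the equatorial neopentyl O4–H free.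

**Compound list**

1 | (S)-3-hydroxy-2,2-dimethylcyclohexan-1-one | O=C1CCC[C@H](O)C1(C)C | starting material
2 | (S)-5-hydroxy-6,6-dimethylcyclohex-2-en-1-one | O=C1C=CC[C@H](O)C1(C)C | intermediate
3 | dilithium (S)-6,6-dimethylcyclohexa-1,3-diene-1,5-diolate (not isolated) | [Li+].[Li+].[O-]C1=CC=C[C@H]([O-])C1(C)C | intermediate
4 | (S)-3-hydroxy-2,2-dimethylcyclohex-4-en-1-one | O=C1CC=C[C@H](O)C1(C)C | intermediate
5 | (3R)-4,5-epoxy-3-hydroxy-2,2-dimethylcyclohexan-1-one, epoxide cis to the hydroxyl (not isolated) | O=C1C[C@@H]2O[C@@H]2[C@H](O)C1(C)C | intermediate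
6 | (4S,5R)-4,5-dihydroxy-6,6-dimethylcyclohex-2-en-1-one | O=C1C=C[C@H](O)[C@H](O)C1(C)C | intermediate
7 | (3aR,7aS)-2,2,4,4-tetramethyl-3a,7a-dihydro-1,3-benzodioxol-5(4H)-one | O=C1C=C[C@@H]2OC(C)(C)O[C@@H]2C1(C)C | intermediate
8 | (3aR,7aS)-6-(hydroxymethyl)-2,2,4,4-tetramethyl-3a,7a-dihydro-1,3-benzodioxol-5(4H)-one | OCC1=C[C@@H]2OC(C)(C)O[C@@H]2C(C)(C)C1=O | intermediate
9 | (3aR,7aS)-6-{[tert-butyl(dimethyl)silyl]oxymethyl}-2,2,4,4-tetramethyl-3a,7a-dihydro-1,3-benzodioxol-5(4H)-one | CC(C)(C)[Si](C)(C)OCC1=C[C@@H]2OC(C)(C)O[C@@H]2C(C)(C)C1=O | intermediate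
10 | lithium enolate of the 6,7-dihydro ketone derived from 9 (not isolated) | CC(C)(C)[Si](C)(C)OCC1=C([O-])C(C)(C)[C@H]2OC(C)(C)O[C@H]2C1.[Li+] | intermediate
11 | (3aR,7aS)-6-{[tert-butyl(dimethyl)silyl]oxymethyl}-2,2,4,4-tetramethyl-3a,4,7,7a-tetrahydro-1,3-benzodioxol-5-yl trifluoromethanesulfonate | CC(C)(C)[Si](C)(C)OCC1=C(OS(=O)(=O)C(F)(F)F)C(C)(C)[C@H]2OC(C)(C)O[C@H]2C1 | intermediate
12 | 4-methyl-5,6-dihydro-2H-pyran-2-one | CC1=CC(=O)OCC1 | starting material
13 | trimethylsilyl (Z)-5-iodo-3-methylpent-2-enoate (not isolated) | ICC/C(C)=C\C(=O)O[Si](C)(C)C | intermediate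
14 | (Z)-5-iodo-3-methylpent-2-enoic acid (not isolated) | ICC/C(C)=C\C(O)=O | intermediate
15 | methyl (Z)-5-iodo-3-methylpent-2-enoate | ICC/C(C)=C\C(=O)OC | intermediate
16 | (Z)-(5-methoxy-3-methyl-5-oxopent-3-en-1-yl)zinc iodide (not isolated) | I[Zn]CC/C(C)=C\C(=O)OC | intermediate
17 | methyl (Z)-5-[(3aR,7aS)-6-{[tert-butyl(dimethyl)silyl]oxymethyl}-2,2,4,4-tetramethyl-3a,4,7,7a-tetrahydro-1,3-benzodioxol-5-yl]-3-methylpent-2-enoate | CC(C)(C)[Si](C)(C)OCC1=C(CC/C(C)=C\C(=O)OC)C(C)(C)[C@H]2OC(C)(C)O[C@H]2C1 | intermediate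
18 | lithium carboxylate of 19 (not isolated) | CC(C)(C)[Si](C)(C)OCC1=C(CC/C(C)=C\C([O-])=O)C(C)(C)[C@H]2OC(C)(C)O[C@H]2C1.[Li+] | intermediate
19 | (Z)-5-[(3aR,7aS)-6-{[tert-butyl(dimethyl)silyl]oxymethyl}-2,2,4,4-tetramethyl-3a,4,7,7a-tetrahydro-1,3-benzodioxol-5-yl]-3-methylpent-2-enoic acid | CC(C)(C)[Si](C)(C)OCC1=C(CC/C(C)=C\C(O)=O)C(C)(C)[C@H]2OC(C)(C)O[C@H]2C1 | intermediate
20 | acyl chloride of 19 (not isolated) | CC(C)(C)[Si](C)(C)OCC1=C(CC/C(C)=C\C(Cl)=O)C(C)(C)[C@H]2OC(C)(C)O[C@H]2C1 | intermediate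
21 | dienylketene O=C=CH–C(CH3)=CH–CH2–(ring A), C7 cis to the ketene carbon (not isolated) | CC(C)(C)[Si](C)(C)OCC1=C(C/C=C(C)\C=C=O)C(C)(C)[C@H]2OC(C)(C)O[C@H]2C1 | intermediate
22 | tricyclic cyclobutanone: 2-methylbicyclo[3.1.1]hept-2-en-6-one fused to ring A across C6–C1; ketone C11 bridges C6 and C9, alkene C8=C10, C15–OTBS on C1, O3/O4 acetonide; C11 and C9 on the ring A face opposite the acetonide | CC(C)(C)[Si](C)(C)OC[C@]12C[C@H](OC3(C)C)[C@H](O3)C(C)(C)[C@]14CC=C(C)[C@H]2C4=O | intermediate
23 | nortricyclanone: target skeleton with C11 ketone, C15–OTBS and O3/O4 acetonide | CC(C)(C)[Si](C)(C)OC[C@]12C[C@H](OC3(C)C)[C@H](O3)C(C)(C)[C@]14C[C@@H]1[C@H]2[C@]1(C)C4=O | intermediate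
24 | C11 alcohol of 23, hydroxyl on the ring A side (C11 epimer of the target configuration) | CC(C)(C)[Si](C)(C)OC[C@]12C[C@H](OC3(C)C)[C@H](O3)C(C)(C)[C@]14C[C@@H]1[C@H]2[C@]1(C)[C@@H]4O | intermediate
25 | C11 methanesulfonate of 24 (not isolated) | CC(C)(C)[Si](C)(C)OC[C@]12C[C@H](OC3(C)C)[C@H](O3)C(C)(C)[C@]14C[C@@H]1[C@H]2[C@]1(C)[C@@H]4OS(C)(=O)=O | intermediate
26 | C11 acetate, acetoxy on the C7 side (target configuration); C15–OTBS; acetonide | CC(C)(C)[Si](C)(C)OC[C@]12C[C@H](OC3(C)C)[C@H](O3)C(C)(C)[C@]14C[C@@H]1[C@H]2[C@]1(C)[C@H]4OC(C)=O | intermediate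
27 | C15 alcohol: C11 acetate, acetonide | OC[C@]12C[C@H](OC3(C)C)[C@H](O3)C(C)(C)[C@]14C[C@@H]1[C@H]2[C@]1(C)[C@H]4OC(C)=O | intermediate
28 | C11/C15 diacetate, O3/O4 acetonide | CC(=O)OC[C@]12C[C@H](OC3(C)C)[C@H](O3)C(C)(C)[C@]14C[C@@H]1[C@H]2[C@]1(C)[C@H]4OC(C)=O | intermediate
29 | C11/C15 diacetate, C3/C4 cis-diol | CC(=O)OC[C@]12C[C@H](O)[C@H](O)C(C)(C)[C@]13C[C@@H]1[C@H]2[C@]1(C)[C@H]3OC(C)=O | intermediate
30 | cyclic methyl orthoacetate on O3/O4 of 29, both epimers at the orthoester carbon (not isolated) | CC(=O)OC[C@]12C[C@H](OC3(C)OC)[C@H](O3)C(C)(C)[C@]14C[C@@H]1[C@H]2[C@]1(C)[C@H]4OC(C)=O | intermediate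
31 | CNP0197219.1 (C3, C11, C15 triacetate, C4 alcohol) | CC(=O)OC[C@]12C[C@H](OC(C)=O)[C@H](O)C(C)(C)[C@]13C[C@@H]1[C@H]2[C@]1(C)[C@H]3OC(C)=O | target

**Summary**

Total step count: 18. Longest linear sequence: 17 steps (steps 1–7 and 9–18; step 8 makes the side-chain reagent).

Steps most likely to fail:

Step 11. The dienylketene may dimerise or polymerise faster than it adds to the hindered tetrasubstituted C1=C6 bond, or it may close in the fused rather than the bridged sense. The fallback sets out from acid 19: amide coupling (Me2NH·HCl, EDC·HCl, HOBt, i-Pr2NEt, CH2Cl2) should give the (Z)-N,N-dimethylamide F1. Tf2O and 2,4,6-collidine in 1,2-dichloroethane (0 → 80 °C) should convert it into the vinylketeniminium triflate F2, a much stronger electrophile that cannot dimerise. Its intramolecular [2+2] cycloaddition should give the cyclobutaniminium triflate F3, and hydrolysis with aqueous NaHCO3 comes back to the route at cyclobutanone 22.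

Step 12. α-Cleavage of the excited cyclobutanone (loss of CO, opening to a ketene) or a 1,3-acyl shift may outrun the 1,2-shift. The fallback sets out from 22 and moves the rearrangement to a chromophore without an α-cleavage channel: NH2OH·HCl/NaOAc in EtOH should give the oxime F4, and Ac2O/pyridine the O-acetyl oxime F5. Acetophenone-sensitised irradiation (350 nm, MeCN) should effect the 1-aza-di-π-methane rearrangement (C=N carbon from C9 to C10, closure C9–C8) to the nortricyclanone O-acetyl oxime F6. Aqueous TiCl3 buffered with NH4OAc in dioxane reduces the N–O bond to the N–H imine F7, which hydrolyses in the same pot and comes back to the route at ketone 23.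

Step 14. The delocalised cation may be captured at a cyclopropane carbon (ring-opened homoallylic acetates) or lose a proton instead of being substituted at C11. The fallback sets out from alcohol 24 and avoids the cation: hydride-transfer equilibration through ketone 23 (Al(O-i-Pr)3, cat. acetone, i-PrOH/toluene, 80 °C; Meerwein–Ponndorf–Verley/Oppenauer) should enrich the less crowded C11 epimeric alcohol F8 (hydroxyl on the C7 side). F8 is separated, the remainder recycled, and acetylation (Ac2O, DMAP, pyridine) comes back to the route at acetate 26.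

**Further compounds**

F1 | step 11 | (Z)-N,N-dimethylamide of acid 19 | CC(C)(C)[Si](C)(C)OCC1=C(CC/C(C)=C\C(=O)N(C)C)C(C)(C)[C@H]2OC(C)(C)O[C@H]2C1
F2 | step 11 | vinylketeniminium triflate from F1 | CC(C)(C)[Si](C)(C)OCC1=C(C/C=C(C)\C=C=[N+](C)C)C(C)(C)[C@H]2OC(C)(C)O[C@H]2C1.[O-]S(=O)(=O)C(F)(F)F
F3 | step 11 | N,N-dimethyl cyclobutaniminium triflate corresponding to 22 | CC(C)(C)[Si](C)(C)OC[C@]12C[C@H](OC3(C)C)[C@H](O3)C(C)(C)[C@]14CC=C(C)[C@H]2C4=[N+](C)C.[O-]S(=O)(=O)C(F)(F)F
F4 | step 12 | oxime of cyclobutanone 22 | CC(C)(C)[Si](C)(C)OC[C@]12C[C@H](OC3(C)C)[C@H](O3)C(C)(C)[C@]14CC=C(C)[C@H]2C4=NO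
F5 | step 12 | O-acetyl oxime of cyclobutanone 22 | CC(C)(C)[Si](C)(C)OC[C@]12C[C@H](OC3(C)C)[C@H](O3)C(C)(C)[C@]14CC=C(C)[C@H]2C4=NOC(C)=O
F6 | step 12 | O-acetyl oxime of nortricyclanone 23 | CC(C)(C)[Si](C)(C)OC[C@]12C[C@H](OC3(C)C)[C@H](O3)C(C)(C)[C@]14C[C@@H]1[C@H]2[C@]1(C)C4=NOC(C)=O
F7 | step 12 | N–H imine of nortricyclanone 23 | CC(C)(C)[Si](C)(C)OC[C@]12C[C@H](OC3(C)C)[C@H](O3)C(C)(C)[C@]14C[C@@H]1[C@H]2[C@]1(C)C4=N
F8 | step 14 | C11 epimer of alcohol 24, hydroxyl on the C7 side | CC(C)(C)[Si](C)(C)OC[C@]12C[C@H](OC3(C)C)[C@H](O3)C(C)(C)[C@]14C[C@@H]1[C@H]2[C@]1(C)[C@H]4O
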